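**Assumption:** the two stereodescriptors in the SMILES are read as 3R (carbinol next to the gem-dimethyl carbon) and 4S (benzylic carbinol), which is a trans-diol; 2,6-dimethoxytoluene and 2,5-dimethoxyphenol are taken as catalogue chemicals.

**Retrosynthetic overview**
- The furan C2–O bond is made last, by a redox-neutral photocycloisomerisation of an isoflavone 2′,5′-quinone (quinone oxygen onto chromone C2–H).
- The C3–C1′ bond comes from a dehydrogenative palladium coupling of a pyranochromone (fragment A) with a chiral chromene-5,8-dione (fragment D).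
- Fragment A: C–H borylation/oxidation of 2,6-dimethoxytoluene fixes the future pyranone oxygen, then acylation, pyranone ring, demethylation, and the chromene ring last (only C8 is free).
- Fragment D: chromene ring on 2,5-dimethoxyphenol, Jacobsen epoxidation (both stereocentres), SN2 hydroxide opening (trans-diol), oxidative demethylation to the quinone.
- Ring order: pyranone of ring A, then the ring A chromene; dihydropyran ring E, then quinone ring D; C3–C1′ bond; furan ring.

**Route**

Step 1
Reactants: 1 2,6-dimethoxytoluene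
Product: 3 3,5-dimethoxy-4-methylphenol, via aryl pinacol boronate 2 (not isolated)
Conditions: [Ir(OMe)(cod)]2 (1.5 mol %), 4,4′-di-tert-butyl-2,2′-bipyridine (3 mol %), B2pin2 (0.6 equiv), THF, 80 °C; then KHSO5 (Oxone), acetone/H2O, 20 °C
Reagents that add atoms: potassium peroxymonosulfate, [K+].[O-]S(=O)(=O)OO (phenol oxygen); bis(pinacolato)diboron, CC1(C)OB(OC1(C)C)B1OC(C)(C)C(C)(C)O1 (boryl group of intermediate 2 only)
Why: Sterically governed iridium-catalysed C–H borylation hits only C4, the one ring carbon not flanked by a substituent, and peroxymonosulfate oxidation of the boronate (1,2-aryl shift from boron to oxygen) gives the phenol whose oxygen becomes the pyranone oxygen, so the later ring closure has no regiochemical choice.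

Step 2
Reactants: 3 3,5-dimethoxy-4-methylphenol
Product: 4 1-(6-hydroxy-2,4-dimethoxy-3-methylphenyl)ethan-1-one
Conditions: Ac2O (1.5 equiv), BF3·OEt2 (3 equiv), 80 °C; then MeOH/H2O, reflux
Reagents that add atoms: acetic anhydride, CC(=O)OC(C)=O
Why: Boron trifluoride-mediated ortho-acylation (O-acylation/Fries rearrangement) goes to the only free nucleophilic position, since the two ortho carbons are equivalent and the para carbon carries the methyl group.

Step 3
Reactants: 4 1-(6-hydroxy-2,4-dimethoxy-3-methylphenyl)ethan-1-one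
Product: 6 5,7-dimethoxy-6-methyl-4H-chromen-4-one, via enaminone 5 (not isolated)
Conditions: Me2NCH(OMe)2 (3 equiv), toluene, 100 °C; evaporate; conc. HCl, CH2Cl2, 40 °C
Reagents that add atoms: N,N-dimethylformamide dimethyl acetal, COC(OC)N(C)C
Why: Enaminone route to chromones (condensation, then acid-induced oxa-Michael addition and loss of dimethylamine); only one ortho-hydroxyl is free, so the 5,7-dimethoxy-6-methyl pattern is unambiguous.

Step 4
Reactants: 6 5,7-dimethoxy-6-methyl-4H-chromen-4-one
Product: 7 5,7-dihydroxy-6-methyl-4H-chromen-4-one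
Conditions: BBr3 (4 equiv), CH2Cl2, −78 °C to 20 °C; MeOH/H2O quench
Reagents that add atoms: none
Why: Lewis-acid cleavage of both aryl methyl ethers (the peri 5-OMe is assisted by chelation to the carbonyl), and with no nucleophile present the pyranone ring cannot open and re-close the other way.

Step 5
Reactants: 7 5,7-dihydroxy-6-methyl-4H-chromen-4-one; 8 3-methylbut-2-enal
Product: 9 5-hydroxy-6,8,8-trimethyl-4H,8H-pyrano[2,3-f]chromen-4-one (fragment A)
Conditions: 8 (3 equiv), pyridine, 120 °C, sealed tube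
Reagents that add atoms: none
Why: Phenol–enal chromene annulation (attack of the acidic 7-phenol through C8, dehydration to an ortho-quinone methide, oxa-6π electrocyclisation); C6 carries the methyl group, so only the angular 7,8-fused pyran can form.

Step 6
Reactants: 10 2,5-dimethoxyphenol; 11 3-chloro-3-methylbut-1-yne
Product: 13 5,8-dimethoxy-2,2-dimethyl-2H-chromene, via aryl propargyl ether 12 (not isolated)
Conditions: K2CO3, KI (cat.), CuI (5 mol %), DMF, 60 °C; then 150 °C
Reagents that add atoms: none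
Why: O-propargylation, then aromatic Claisen rearrangement to the only free ortho carbon, 1,5-hydrogen shift and oxa-6π electrocyclisation (propargyl ether chromene synthesis).

Step 7
Reactants: 13 5,8-dimethoxy-2,2-dimethyl-2H-chromene
Product: 14 (3R,4R)-3,4-epoxy-5,8-dimethoxy-2,2-dimethylchromane
Conditions: (R,R)-(salen)MnCl [chloro{(R,R)-N,N′-bis(3,5-di-tert-butylsalicylidene)cyclohexane-1,2-diaminato}manganese] (3 mol %), aq. NaOCl (pH 11.3), 4-phenylpyridine N-oxide (20 mol %), CH2Cl2, 0 °C
Reagents that add atoms: sodium hypochlorite, [Na+].[O-]Cl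
Why: Jacobsen–Katsuki epoxidation, for which 2,2-dimethylchromenes are the best substrate class; the (R,R)-salen complex of trivalent manganese delivers oxygen to one face of the cis alkene and sets both centres as 3R,4R.

Step 8
Reactants: 14 (3R,4R)-3,4-epoxy-5,8-dimethoxy-2,2-dimethylchromane
Product: 15 (3R,4S)-5,8-dimethoxy-2,2-dimethyl-3,4-dihydro-2H-chromene-3,4-diol (trans)
Conditions: aq. KOH (2 M), 1,4-dioxane, 90 °C
Reagents that add atoms: water, O
Why: SN2 epoxide opening by hydroxide at benzylic C4 (C3 is neopentyl) with inversion gives the trans-(3R,4S) diol; base avoids the benzylic cation that acid would form on this electron-rich ring and that would leak to the cis diol.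

Step 9
Reactants: 15 (3R,4S)-5,8-dimethoxy-2,2-dimethyl-3,4-dihydro-2H-chromene-3,4-diol
Product: 16 (3R,4S)-3,4-dihydroxy-2,2-dimethyl-3,4-dihydro-2H-chromene-5,8-dione (fragment D)
Conditions: (NH4)2Ce(NO3)6 (2.5 equiv), MeCN/H2O 2:1, 0 °C, 15 min
Reagents that add atoms: water, O
Why: Oxidative demethylation of the para-dimethoxyarene by tetravalent cerium (arene radical cation, ipso attack of water, loss of methanol) gives the 2-alkoxy-1,4-benzoquinone without touching the carbinol centres.

Step 10
Reactants: 9 5-hydroxy-6,8,8-trimethyl-4H,8H-pyrano[2,3-f]chromen-4-one; 16 (3R,4S)-3,4-dihydroxy-2,2-dimethyl-3,4-dihydro-2H-chromene-5,8-dione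
Product: 17 3-[(3R,4S)-3,4-dihydroxy-2,2-dimethyl-5,8-dioxo-3,4,5,8-tetrahydro-2H-chromen-6-yl]-5-hydroxy-6,8,8-trimethyl-4H,8H-pyrano[2,3-f]chromen-4-one
Conditions: Pd(OAc)2 (10 mol %), AgOAc (2.2 equiv), PivOH (2 equiv), 16 (1.5 equiv), 1,4-dioxane, 90 °C, amber glassware
Reagents that add atoms: none
Why: Dehydrogenative (oxidative Heck-type) C–H/C–H cross-coupling of chromones with quinones: pivalate-assisted palladation of chromone C3 by divalent palladium, insertion into the quinone C6=C7 bond with the chromonyl group going to C6 (β to the more electrophilic C8 carbonyl, the C5 carbonyl being a deactivated vinylogous ester), β-hydride elimination, and reoxidation of zerovalent palladium by AgOAc.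

Step 11
Reactants: 17 the isoflavone 2′,5′-quinone from step 10
Product: 18 CNP0351839.1 (target coumaronochromone)
Conditions: blue LEDs (450 nm), degassed MeCN (2 mM), 20 °C
Reagents that add atoms: none
Why: Proposed new method: visible-light excitation of the quinone (n→π*/intramolecular charge transfer from the electron-rich chromone enol ether) lets the C5 quinone oxygen, held next to chromone C2–H, bond to C2, and the resulting 2H intermediate aromatises by proton shift to the other quinone oxygen, so the furan C–O bond and the 5′-OH form in a redox-neutral isomerisation with no reagent that could touch the chromene or the diol stereocentres; the closest known reaction is the photocyclisation of 2-aryl-1,4-benzoquinones to 2-hydroxydibenzofurans, not yet shown for a 3-quinonylchromone where the accepting carbon is C2–H of a 4-pyranone.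

**Compound list**

1 | 2,6-dimethoxytoluene | COc1cccc(OC)c1C | starting material
2 | 2-(3,5-dimethoxy-4-methylphenyl)-4,4,5,5-tetramethyl-1,3,2-dioxaborolane | COc1cc(B2OC(C)(C)C(C)(C)O2)cc(OC)c1C | intermediate
3 | 3,5-dimethoxy-4-methylphenol | COc1cc(O)cc(OC)c1C | intermediate
4 | 1-(6-hydroxy-2,4-dimethoxy-3-methylphenyl)ethan-1-one | CC(=O)c1c(O)cc(OC)c(C)c1OC | intermediate
5 | (E)-3-(dimethylamino)-1-(6-hydroxy-2,4-dimethoxy-3-methylphenyl)prop-2-en-1-one | CN(C)/C=C/C(=O)c1c(O)cc(OC)c(C)c1OC | intermediate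
6 | 5,7-dimethoxy-6-methyl-4H-chromen-4-one | COc1cc2occc(=O)c2c(OC)c1C | intermediate
7 | 5,7-dihydroxy-6-methyl-4H-chromen-4-one | Cc1c(O)cc2occc(=O)c2c1O | intermediate
8 | 3-methylbut-2-enal | CC(C)=CC=O | starting material
9 | 5-hydroxy-6,8,8-trimethyl-4H,8H-pyrano[2,3-f]chromen-4-one | Cc1c2c(c3occc(=O)c3c1O)C=CC(C)(C)O2 | intermediate
10 | 2,5-dimethoxyphenol | COc1ccc(OC)c(O)c1 | starting material
11 | 3-chloro-3-methylbut-1-yne | CC(C)(Cl)C#C | starting material
12 | 1,4-dimethoxy-2-[(2-methylbut-3-yn-2-yl)oxy]benzene | COc1ccc(OC)c(OC(C)(C)C#C)c1 | intermediate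
13 | 5,8-dimethoxy-2,2-dimethyl-2H-chromene | COc1ccc(OC)c2OC(C)(C)C=Cc12 | intermediate
14 | (3R,4R)-3,4-epoxy-5,8-dimethoxy-2,2-dimethylchromane | COc1ccc(OC)c2OC(C)(C)[C@@H]3O[C@@H]3c12 | intermediate
15 | (3R,4S)-5,8-dimethoxy-2,2-dimethyl-3,4-dihydro-2H-chromene-3,4-diol | COc1ccc(OC)c2OC(C)(C)[C@H](O)[C@@H](O)c12 | intermediate
16 | (3R,4S)-3,4-dihydroxy-2,2-dimethyl-3,4-dihydro-2H-chromene-5,8-dione | CC1(C)OC2=C(C(=O)C=CC2=O)[C@H](O)[C@H]1O | intermediate
17 | 3-[(3R,4S)-3,4-dihydroxy-2,2-dimethyl-5,8-dioxo-3,4,5,8-tetrahydro-2H-chromen-6-yl]-5-hydroxy-6,8,8-trimethyl-4H,8H-pyrano[2,3-f]chromen-4-one | Cc1c2c(c3occ(C4=CC(=O)C5=C(C4=O)[C@H](O)[C@@H](O)C(C)(C)O5)c(=O)c3c1O)C=CC(C)(C)O2 | intermediate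
18 | CNP0351839.1: benzofuro[2,3-b]chromen-4-one with 5-OH, 6-Me, a 2,2-dimethyl-2H-pyran fused at C7(O)/C8, 5′-OH, and a trans-(3R,4S)-3,4-dihydroxy-2,2-dimethyl-3,4-dihydro-2H-pyran fused at C3′(C)/C4′(O) | Cc1c2c(c3oc4oc5c6c(c(O)cc5c4c(=O)c3c1O)OC(C)(C)[C@H](O)[C@H]6O)C=CC(C)(C)O2 | target

**Step count and risks**

Total step count: 11. Longest linear sequence: 7 steps (steps 1–5, 10, 11).

Most likely to fail, step 11 (the proposed photocycloisomerisation): the excited quinone could instead abstract hydrogen from the side-chain carbinol or simply return to the ground state. The fallback uses known chemistry, sets out from 17 and comes back at 18. Aqueous Na2S2O4/EtOAc reduces the quinone to the 2′,5′-dihydroxyisoflavone F1. TBSCl/imidazole at 0 °C silylates the unhindered 5′-phenol (the 2′-phenol is flanked on both sides, the 5-OH is chelated) to give the mono-silyl ether F2. DDQ in 1,4-dioxane at 20 °C, the established oxidative cyclisation of 2′-hydroxyisoflavones to coumaronochromones, gives the silylated coumaronochromone F3, and TBAF/AcOH in THF releases 18.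

Second, step 10 (dehydrogenative coupling): the chromene alkene and the free diol may interfere with palladium, and the hydrogen bond from the C4 hydroxyl to the C5 carbonyl could erode the C6 selectivity. The fallback is a Suzuki–Miyaura route; it sets out from 4 (through enaminone 5) and from 15 and comes back at 17. Iodine in CHCl3 cyclises 5 to the 3-iodochromone F4, BBr3 gives the dihydroxy iodochromone F5, and 8 in pyridine at 120 °C gives the iodo pyranochromone F6. In parallel, NBS in MeCN at 0 °C brominates 15 para to the ring oxygen to give the aryl bromide F7, and B2pin2, PdCl2(dppf), KOAc in 1,4-dioxane at 80 °C give the aryl boronate F8. Coupling of F6 with F8 (Pd(PPh3)4, aq. Na2CO3, DME, 80 °C) gives the 2′,5′-dimethoxyisoflavone F9, and (NH4)2Ce(NO3)6 in MeCN/H2O at 0 °C gives 17.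

Third, step 9 (cerium oxidation with a free benzylic diol): the arene radical cation can fragment the C3–C4 bond with help from the free hydroxyl, or the glycol can be cleaved. The fallback masks the diol; it sets out from 15 and comes back at 16. 2,2-Dimethoxypropane with camphorsulfonic acid (cat.) in acetone gives the trans-acetonide F10. (NH4)2Ce(NO3)6 in MeCN/H2O at 0 °C gives the acetonide quinone F11, and aqueous AcOH at 60 °C hydrolyses the strained trans-fused ketal at the electron-poor quinone stage, where no benzylic cation can form, to give 16.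

Further compounds

F1 | step 11 | 3-[(3R,4S)-3,4,5,8-tetrahydroxy-2,2-dimethyl-3,4-dihydro-2H-chromen-6-yl]-5-hydroxy-6,8,8-trimethyl-4H,8H-pyrano[2,3-f]chromen-4-one | Cc1c2c(c3occ(-c4cc(O)c5OC(C)(C)[C@H](O)[C@@H](O)c5c4O)c(=O)c3c1O)C=CC(C)(C)O2
F2 | step 11 | 3-[(3R,4S)-8-(tert-butyldimethylsilyloxy)-3,4,5-trihydroxy-2,2-dimethyl-3,4-dihydro-2H-chromen-6-yl]-5-hydroxy-6,8,8-trimethyl-4H,8H-pyrano[2,3-f]chromen-4-one | Cc1c2c(c3occ(-c4cc(O[Si](C)(C)C(C)(C)C)c5OC(C)(C)[C@H](O)[C@@H](O)c5c4O)c(=O)c3c1O)C=CC(C)(C)O2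
F3 | step 11 | 5′-O-tert-butyldimethylsilyl ether of 18 | Cc1c2c(c3oc4oc5c6c(c(O[Si](C)(C)C(C)(C)C)cc5c4c(=O)c3c1O)OC(C)(C)[C@H](O)[C@H]6O)C=CC(C)(C)O2
F4 | step 10 | 3-iodo-5,7-dimethoxy-6-methyl-4H-chromen-4-one | COc1cc2occ(I)c(=O)c2c(OC)c1C
F5 | step 10 | 5,7-dihydroxy-3-iodo-6-methyl-4H-chromen-4-one | Cc1c(O)cc2occ(I)c(=O)c2c1O
F6 | step 10 | 5-hydroxy-3-iodo-6,8,8-trimethyl-4H,8H-pyrano[2,3-f]chromen-4-one | Cc1c2c(c3occ(I)c(=O)c3c1O)C=CC(C)(C)O2
F7 | step 10 | (3R,4S)-6-bromo-5,8-dimethoxy-2,2-dimethyl-3,4-dihydro-2H-chromene-3,4-diol | COc1c(Br)cc(OC)c2OC(C)(C)[C@H](O)[C@@H](O)c12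
F8 | step 10 | (3R,4S)-5,8-dimethoxy-2,2-dimethyl-6-(4,4,5,5-tetramethyl-1,3,2-dioxaborolan-2-yl)-3,4-dihydro-2H-chromene-3,4-diol | COc1c(B3OC(C)(C)C(C)(C)O3)cc(OC)c2OC(C)(C)[C@H](O)[C@@H](O)c12
F9 | step 10 | 3-[(3R,4S)-3,4-dihydroxy-5,8-dimethoxy-2,2-dimethyl-3,4-dihydro-2H-chromen-6-yl]-5-hydroxy-6,8,8-trimethyl-4H,8H-pyrano[2,3-f]chromen-4-one | Cc1c2c(c3occ(-c4cc(OC)c5OC(C)(C)[C@H](O)[C@@H](O)c5c4OC)c(=O)c3c1O)C=CC(C)(C)O2
F10 | step 9 | (3R,4S)-3,4-O-isopropylidene-5,8-dimethoxy-2,2-dimethylchromane-3,4-diol | COc1ccc(OC)c2OC(C)(C)[C@@H]3OC(C)(C)O[C@H]3c12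
F11 | step 9 | (3R,4S)-3,4-O-isopropylidene-3,4-dihydroxy-2,2-dimethyl-3,4-dihydro-2H-chromene-5,8-dione | O=C1C=CC(=O)C2=C1[C@@H]1OC(C)(C)O[C@H]1C(C)(C)O2
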